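## Retrosynthetic overview

1. The furanone unit O–C3=C2–C1(=O)–C10 is a vinylogous ester, that is, an α′-oxido ynone. It is cut at O–C3 and C1–C2 into an enyne acetylide (C2) and an activated lactic acid unit, with C1, C10, C14 and the ring O held in a 2-tert-butyl-1,3-dioxolan-4-one.
2. Enabling feature: the cis-fused C6–C7 butyrolactone holds the C5 arm (enyne) and the C8 arm (dioxolanone) on one face. The linear C2≡C3–C4 rod can reach only the carbonyl C1.
3. C4–C5 comes from a Nozaki–Hiyama–Kishi addition of an enynyl triflate. C6–C7 and the lactone come from a Z-type 2-carbomethoxy-allylboronate plus (S)-glyceraldehyde acetonide, a chiral controller that is later cut down to the C5 aldehyde.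
4. C8–O comes from a catalyst-controlled SN2′ allylic esterification with isobutyric acid. C10 comes from self-regeneration of the stereocentre of (S)-lactic acid.
5. Ring order: dioxolanone (temporary), then γ-lactone, then the 10-membered carbocycle followed by the furanone and oxa-bridge, both in the key step.

Key step: step 16

Remark: germacrane numbering is used for all intermediates (C1–C3 and C10 furanone, C6/C7 lactone fusion, C11–C13 methylene lactone, C14 methyl, C15 methylene on C4). Compounds 4, 15, 18 and 22 are taken as purchasable.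

## Route

Step 1
Reactants: 1 (S)-lactic acid; 2 pivalaldehyde
Product: 3 (2S,5S)-2-tert-butyl-5-methyl-1,3-dioxolan-4-one (cis)
Conditions: TsOH·H2O (cat.), H2SO4 (cat.), pentane, reflux, Dean–Stark; crystallisation at −78 °C
Reagents that add atoms: none
Why: Acid-catalysed acetalisation in which the lactic acid centre (future C10) induces the cis acetal centre, and crystallisation should give the pure cis isomer needed for self-regeneration of the stereocentre.

Step 2
Reactants: 4 (Z)-4-(tert-butyldimethylsilyloxy)but-2-en-1-ol
Product: 5 (Z)-4-bromobut-2-enyl tert-butyldimethylsilyl ether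
Conditions: CBr4, PPh3, CH2Cl2, 0 °C
Reagents that add atoms: carbon tetrabromide BrC(Br)(Br)Br
Why: Appel bromination of a primary allylic alcohol under neutral conditions should keep the Z geometry and the silyl ether.

Step 3
Reactants: 3 dioxolanone; 5 allylic bromide
Product: 6 (2S,5R)-2-tert-butyl-5-[(Z)-4-(tert-butyldimethylsilyloxy)but-2-enyl]-5-methyl-1,3-dioxolan-4-one
Conditions: LDA, THF, −78 °C; then 5, −78 → −30 °C
Reagents that add atoms: none
Why: Enolate alkylation with self-regeneration of the stereocentre; the SN2 attack on the reactive allylic bromide takes place anti to the tert-butyl group and sets the quaternary C10 (R) with net retention.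

Step 4
Reactants: 6 silyl ether
Product: 7 (2S,5R)-2-tert-butyl-5-[(Z)-4-hydroxybut-2-enyl]-5-methyl-1,3-dioxolan-4-one
Conditions: HF·pyridine, THF, 0 °C
Reagents that add atoms: none
Why: Fluoride desilylation under weakly acidic conditions leaves the acylal ring intact, and the primary alcohol could only lactonise through an unfavourable seven-membered ring.

Step 5
Reactants: 7 allylic alcohol
Product: 8 (Z)-allylic trichloroacetimidate of 7
Conditions: Cl3CCN, DBU (cat.), CH2Cl2, 0 °C
Reagents that add atoms: trichloroacetonitrile N#CC(Cl)(Cl)Cl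
Why: Base-catalysed addition of the alcohol to trichloroacetonitrile (imidate formation) is fast at 0 °C and installs the directing leaving group for the next step.

Step 6
Reactants: 8 imidate; 9 isobutyric acid
Product: 10 (8R,10R)-branched allylic isobutyrate with terminal vinyl group (C7=CH2)
Conditions: [COP-OAc]2 (1 mol %, the antipode that gives 8R), CH2Cl2, 23 °C
Reagents that add atoms: none
Why: Palladium(II)-catalysed enantioselective SN2′ allylic esterification of a Z-imidate sets C8 under catalyst control and delivers the final isobutyrate directly, so no free C8 hydroxyl ever exists that could lactonise onto C1.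

Step 7
Reactants: 10 vinyl ester
Product: 11 (8R,10R)-α-isobutyryloxy aldehyde (C7 aldehyde)
Conditions: O3, CH2Cl2, −78 °C; Me2S
Reagents that add atoms: ozone [O-][O+]=O
Why: Ozonolysis with reductive work-up cleaves the only alkene under neutral conditions, and the aldehyde is used at once to avoid epimerisation at C8.

Step 8
Reactants: 11 aldehyde; 12 methyl (triphenylphosphoranylidene)acetate
Product: 14 methyl (Z)-2-iodo-4-isobutyryloxy-enoate (C7=C11; iodine cis to C8), via iodo ylide 13 (not isolated)
Conditions: 12, NIS, CH2Cl2, −20 °C; then 11, rt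
Reagents that add atoms: N-iodosuccinimide O=C1CCC(=O)N1I
Why: Wittig olefination with a stabilised α-iodo ylide is base-free and should place the ester trans to the C8 chain, which is the geometry that later makes the allyl donor Z-type.

Step 9
Reactants: 14 iodo enoate; 15 2-(iodomethyl)-4,4,5,5-tetramethyl-1,3,2-dioxaborolane
Product: 17 methyl (E)-2-(pinacolatoborylmethyl)-enoate (CH2B cis to the C8 chain), via borylmethylzinc iodide 16 (not isolated)
Conditions: 15, Zn dust, THF, rt; then 14, Pd(PPh3)4 (5 mol %), THF, rt
Reagents that add atoms: none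
Why: Negishi coupling of a borylmethylzinc reagent with an alkenyl iodide proceeds with retention of geometry, and oxidative addition into C–I at room temperature should outrun ionisation of the allylic ester.

Step 10
Reactants: 17 allylboronate; 18 (S)-2,2-dimethyl-1,3-dioxolane-4-carbaldehyde
Product: 20 (6R,7R,8R,10R)-cis-α-methylene-γ-butyrolactone carrying the (S)-dioxolane on C6, via homoallyl borate 19 (not isolated)
Conditions: Sc(OTf)3 (10 mol %), toluene, 0 °C → rt; then TsOH·H2O (cat.)
Reagents that add atoms: none
Why: Lewis-acid-catalysed allylboration through a closed chair followed by lactonisation. The Z-type donor gives the syn adduct (cis lactone, C7), Cornforth/Felkin control by the α-alkoxy aldehyde sets C6 anti to the dioxolane oxygen, and A(1,3) strain at C8 (H inside, C9 chain anti to the forming bond) should reinforce this face.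

Step 11
Reactants: 20 lactone acetonide
Product: 21 (6R,7R,8R,10R)-lactone aldehyde (C5 aldehyde on C6)
Conditions: H5IO6, EtOAc, rt
Reagents that add atoms: none
Why: One-pot hydrolysis of the terminal acetonide and glycol cleavage removes the spent controller, while the hindered tert-butyl acylal, the lactone and the ester should survive; the aldehyde is used crude to avoid epimerisation at C6.

Step 12
Reactants: 22 4-(trimethylsilyl)but-3-yn-2-one
Product: 23 4-(trimethylsilyl)but-1-en-3-yn-2-yl triflate
Conditions: Tf2O, 2,6-di-tert-butyl-4-methylpyridine, CH2Cl2, 0 °C → rt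
Reagents that add atoms: triflic anhydride O=S(=O)(OS(=O)(=O)C(F)(F)F)C(F)(F)F
Why: Enol triflation of an alkynyl methyl ketone with a non-nucleophilic base can only enolise toward the methyl group and gives the C2–C4/C15 building block.

Step 13
Reactants: 21 aldehyde; 23 enynyl triflate
Product: 24 (5S,6R,7R,8R,10R)-C-silylated enynol (C5–OH, C4=C15H2, C2≡C3–SiMe3)
Conditions: CrCl2, NiCl2 (cat.), DMF, rt
Reagents that add atoms: none
Why: The Nozaki–Hiyama–Kishi reaction adds the alkenylchromium species only to the aldehyde, and polar Felkin–Anh attack anti to the C6–O bond should set C5 anti to the lactone oxygen (5S).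

Step 14
Reactants: 24 C-silyl enynol
Product: 25 (5S,6R,7R,8R,10R)-terminal enynol
Conditions: AgNO3 (10 mol %), CH2Cl2/MeOH/H2O, rt
Reagents that add atoms: none
Why: Silver(I)-catalysed protiodesilylation of an alkynylsilane is neutral and should spare the methylene lactone, the ester and the acylal, which carbonate or fluoride might attack.

Step 15
Reactants: 25 enynol
Product: 26 (5S,6R,7R,8R,10R)-5-O-triethylsilyl seco precursor
Conditions: TESCl, imidazole, CH2Cl2, 0 °C
Reagents that add atoms: chlorotriethylsilane CC[Si](Cl)(CC)CC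
Why: Silylation blocks the C5 hydroxyl, whose alkoxide would otherwise translactonise onto C12 under the basic key step.

Step 16
Reactants: 26 seco precursor
Product: 29 5-O-triethylsilyl ether of the target, via lithium acetylide 27 (not isolated), via cyclodecynone alkoxide 28 (not isolated)
Conditions: LiHMDS (4 equiv), THF, −78 °C, 26 added by syringe pump (final 1 mM), → −20 °C; t-BuOH (10 equiv), −20 → 0 °C; AcOH
Reagents that add atoms: none
Why: Proposed new method: LiHMDS removes the most acidic proton of 26 (the enyne C2–H), and the lithium acetylide attacks the acylal carbonyl C1 of the dioxolanone (10-exo-trig), which is the most electrophilic of the three ester-type carbonyls and the only one the rigid C2≡C3–C4 rod can reach, since attack at the lactone or isobutyrate carbonyl would force the alkyne into a 7- or 9-membered ring. The tetrahedral adduct collapses and the hemiacetal alkoxide expels pivalaldehyde (intercepted by excess LiHMDS as its N-silyl imine so that it cannot capture acetylide), leaving the C10 alkoxide beside a bent cyclodec-2-ynone. This alkoxide adds to C3 in the favoured 5-endo-dig mode while t-BuOH protonates C2, which closes the 3(2H)-furanone and with it the nine-membered oxa-bridge irreversibly. The closest known reaction types are the acylation of organolithiums and ester enolates by 1,3-dioxolan-4-ones (α-hydroxy ketone and tetronic acid syntheses), the acetylide-to-carbonyl closure of ten-membered enediyne rings and the alkoxide-induced 5-endo-dig closure of α′-hydroxy ynones; what is new is their union in one medium-ring cascade. No stereocentre is formed: C10 keeps the configuration stored in the dioxolanone because neither C10–O nor C10–C1 is broken, and C5–C8 are not touched at these temperatures. Ring closure over oligomerisation is secured by slow addition to high dilution, by the cis-fused lactone that holds both arms on one face, by the quaternary C10 and by delivery of the tethered acetylide to the carbonyl face anti to tert-butyl.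

Step 17
Reactants: 29 silyl ether
Product: 30 target CNP0384113.1 (5S,6R,7R,8R,10R)
Conditions: HF·pyridine, pyridine, THF, 0 °C
Reagents that add atoms: none
Why: Buffered fluoride desilylation of a secondary triethylsilyl ether is mild enough for the methylene lactone, the cross-conjugated furanone and the ester, and touches no stereocentre.

## Compound list

1 | (S)-lactic acid | C[C@H](O)C(=O)O | starting material
2 | pivalaldehyde | CC(C)(C)C=O | starting material
3 | (2S,5S)-2-tert-butyl-5-methyl-1,3-dioxolan-4-one | C[C@@H]1O[C@H](C(C)(C)C)OC1=O | intermediate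
4 | (Z)-4-(tert-butyldimethylsilyloxy)but-2-en-1-ol | OC/C=C\CO[Si](C)(C)C(C)(C)C | starting material
5 | (Z)-4-bromobut-2-enyl tert-butyldimethylsilyl ether | BrC/C=C\CO[Si](C)(C)C(C)(C)C | intermediate
6 | (2S,5R)-alkylated dioxolanone, Z-silyloxybutenyl side chain | CC(C)(C)[Si](C)(C)OC/C=C\C[C@@]1(C)O[C@H](C(C)(C)C)OC1=O | intermediate
7 | (2S,5R)-dioxolanone with (Z)-4-hydroxybut-2-enyl chain | OC/C=C\C[C@@]1(C)O[C@H](C(C)(C)C)OC1=O | intermediate
8 | (Z)-allylic trichloroacetimidate | N=C(OC/C=C\C[C@@]1(C)O[C@H](C(C)(C)C)OC1=O)C(Cl)(Cl)Cl | intermediate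
9 | isobutyric acid | CC(C)C(=O)O | starting material
10 | (8R,10R)-branched allylic isobutyrate | C=C[C@H](OC(=O)C(C)C)C[C@@]1(C)O[C@H](C(C)(C)C)OC1=O | intermediate
11 | (8R,10R)-α-isobutyryloxy aldehyde | O=C[C@H](OC(=O)C(C)C)C[C@@]1(C)O[C@H](C(C)(C)C)OC1=O | intermediate
12 | methyl (triphenylphosphoranylidene)acetate | COC(=O)C=P(c1ccccc1)(c1ccccc1)c1ccccc1 | starting material
13 | methyl iodo(triphenylphosphoranylidene)acetate | COC(=O)C(I)=P(c1ccccc1)(c1ccccc1)c1ccccc1 | intermediate
14 | methyl (Z)-2-iodo enoate, 8R,10R | COC(=O)/C(I)=C/[C@H](OC(=O)C(C)C)C[C@@]1(C)O[C@H](C(C)(C)C)OC1=O | intermediate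
15 | 2-(iodomethyl)-4,4,5,5-tetramethyl-1,3,2-dioxaborolane | ICB1OC(C)(C)C(C)(C)O1 | starting material
16 | (pinacolatoborylmethyl)zinc iodide | I[Zn]CB1OC(C)(C)C(C)(C)O1 | intermediate
17 | methyl (E)-2-(pinacolatoborylmethyl) enoate, 8R,10R | COC(=O)/C(CB1OC(C)(C)C(C)(C)O1)=C/[C@H](OC(=O)C(C)C)C[C@@]1(C)O[C@H](C(C)(C)C)OC1=O | intermediate
18 | (S)-2,2-dimethyl-1,3-dioxolane-4-carbaldehyde | O=C[C@@H]1COC(C)(C)O1 | starting material
19 | syn homoallyl pinacol borate (6R,7S,8R,10R) | COC(=O)C(=C)[C@@H]([C@@H](OB1OC(C)(C)C(C)(C)O1)[C@@H]1COC(C)(C)O1)[C@H](OC(=O)C(C)C)C[C@@]1(C)O[C@H](C(C)(C)C)OC1=O | intermediate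
20 | cis-α-methylene lactone with (S)-dioxolane on C6 | C=C1C(=O)O[C@@H]([C@@H]2COC(C)(C)O2)[C@H]1[C@H](OC(=O)C(C)C)C[C@@]1(C)O[C@H](C(C)(C)C)OC1=O | intermediate
21 | cis-lactone C5 aldehyde | C=C1C(=O)O[C@@H](C=O)[C@H]1[C@H](OC(=O)C(C)C)C[C@@]1(C)O[C@H](C(C)(C)C)OC1=O | intermediate
22 | 4-(trimethylsilyl)but-3-yn-2-one | CC(=O)C#C[Si](C)(C)C | starting material
23 | 4-(trimethylsilyl)but-1-en-3-yn-2-yl triflate | C=C(OS(=O)(=O)C(F)(F)F)C#C[Si](C)(C)C | intermediate
24 | (5S)-C-silylated enynol | C=C1C(=O)O[C@@H]([C@@H](O)C(=C)C#C[Si](C)(C)C)[C@H]1[C@H](OC(=O)C(C)C)C[C@@]1(C)O[C@H](C(C)(C)C)OC1=O | intermediate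
25 | (5S)-terminal enynol | C=C1C(=O)O[C@@H]([C@@H](O)C(=C)C#C)[C@H]1[C@H](OC(=O)C(C)C)C[C@@]1(C)O[C@H](C(C)(C)C)OC1=O | intermediate
26 | 5-O-triethylsilyl seco precursor | C=C1C(=O)O[C@@H]([C@@H](O[Si](CC)(CC)CC)C(=C)C#C)[C@H]1[C@H](OC(=O)C(C)C)C[C@@]1(C)O[C@H](C(C)(C)C)OC1=O | intermediate
27 | lithium acetylide of 26 | C=C1C(=O)O[C@@H]([C@@H](O[Si](CC)(CC)CC)C(=C)C#C[Li])[C@H]1[C@H](OC(=O)C(C)C)C[C@@]1(C)O[C@H](C(C)(C)C)OC1=O | intermediate
28 | lithium C10 alkoxide of the cyclodec-2-ynone | C=C1C(=O)O[C@@H]2[C@H]1[C@H](OC(=O)C(C)C)C[C@@](C)([O-])C(=O)C#CC(=C)[C@@H]2O[Si](CC)(CC)CC.[Li+] | intermediate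
29 | 5-O-triethylsilyl ether of the target | C=C1C(=O)O[C@@H]2[C@H]1[C@H](OC(=O)C(C)C)C[C@@]1(C)OC(=CC1=O)C(=C)[C@@H]2O[Si](CC)(CC)CC | intermediate
30 | CNP0384113.1 | C=C1C(=O)O[C@@H]2[C@H]1[C@H](OC(=O)C(C)C)C[C@@]1(C)OC(=CC1=O)C(=C)[C@@H]2O | target

## Step count and risks

Total step count: 17. Longest linear sequence: 15 (steps 1, 3–11, 13–17).

**Step 16.** The acetylide may oligomerise or be captured by the released aldehyde. The base may also enolise the isobutyrate before the medium ring closes. The fallback sets out from 20 and comes back at 30. It closes the carbocycle at C4–C5 instead and leaves the furanone closure to a separate known reaction.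
- 23 is protiodesilylated with catalytic AgNO3 to but-1-en-3-yn-2-yl triflate F1.
- The lithium acetylide of F1 (LiHMDS, −78 °C) acylates intermolecularly at the dioxolanone of 20 to give the open-chain α′-hydroxy ynone F2.
- TESOTf and 2,6-lutidine give the C10 silyl ether F3, and H5IO6 gives the C5 aldehyde F4.
- An intramolecular Nozaki–Hiyama–Kishi reaction closes the cyclodecynone F5. This reaction type is established for medium rings that carry an exocyclic methylene next to the new carbinol.
- HF·pyridine gives the hydroxy ynone F6, and a cationic gold(I) catalyst closes it 5-endo-dig to 30.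

**Step 10.** The electron-poor, Z-substituted allylboronate may add too slowly. The facial preferences of C8 and of the aldehyde may oppose each other, and the Lewis acid may ionise the allylic isobutyrate. The fallback sets out from 17 and comes back at 20. KHF2 converts 17 into the potassium allyltrifluoroborate F7. With BF3·OEt2 at −78 °C, F7 reacts with 18 as the far more reactive allyldifluoroborane through the same closed chair. Acid-catalysed lactonisation then gives 20.

**Step 13.** Facial selectivity at C5 may be poor, C6 may epimerise, or chromium(II) may reductively damage the α-acyloxy aldehyde. The fallback sets out from 24 (as an epimer mixture at C5) and comes back at 24. Dess–Martin oxidation gives the cross-conjugated enynone F8. An oxazaborolidine-catalysed borane reduction then sets C5 under reagent control instead of substrate control.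

## Further compounds

F1 | step 16 | but-1-en-3-yn-2-yl triflate | C=C(OS(=O)(=O)C(F)(F)F)C#C
F2 | step 16 | open-chain α′-hydroxy ynone | C=C1C(=O)O[C@@H]([C@@H]2COC(C)(C)O2)[C@H]1[C@H](OC(=O)C(C)C)C[C@@](C)(O)C(=O)C#CC(=C)OS(=O)(=O)C(F)(F)F
F3 | step 16 | C10 triethylsilyl ether of F2 | C=C1C(=O)O[C@@H]([C@@H]2COC(C)(C)O2)[C@H]1[C@H](OC(=O)C(C)C)C[C@@](C)(O[Si](CC)(CC)CC)C(=O)C#CC(=C)OS(=O)(=O)C(F)(F)F
F4 | step 16 | C5 aldehyde with ynone triflate arm | C=C1C(=O)O[C@@H](C=O)[C@H]1[C@H](OC(=O)C(C)C)C[C@@](C)(O[Si](CC)(CC)CC)C(=O)C#CC(=C)OS(=O)(=O)C(F)(F)F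
F5 | step 16 | 10-O-triethylsilyl cyclodecynone | C=C1C(=O)O[C@@H]2[C@H]1[C@H](OC(=O)C(C)C)C[C@@](C)(O[Si](CC)(CC)CC)C(=O)C#CC(=C)[C@@H]2O
F6 | step 16 | macrocyclic α′-hydroxy ynone | C=C1C(=O)O[C@@H]2[C@H]1[C@H](OC(=O)C(C)C)C[C@@](C)(O)C(=O)C#CC(=C)[C@@H]2O
F7 | step 10 | potassium allyltrifluoroborate | COC(=O)/C(C[B-](F)(F)F)=C/[C@H](OC(=O)C(C)C)C[C@@]1(C)O[C@H](C(C)(C)C)OC1=O.[K+]
F8 | step 13 | C5 enynone | C=C1C(=O)O[C@@H](C(=O)C(=C)C#C[Si](C)(C)C)[C@H]1[C@H](OC(=O)C(C)C)C[C@@]1(C)O[C@H](C(C)(C)C)OC1=O
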